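The route rests on cutting the C2–C3 bond of ring C (the dihydropyranone O1–C2–C3–C4–C4a–C8a) of the dihydrokaempferol half. The feature exploited is the C3-OH/C4=O ketol beside the benzylic O1–C2 ether: the 3-OH oxygen can be a former ring atom. The precursor is thus a racemic seven-membered 1,3-benzodioxepin-5-one, the cyclic acetal of 4-benzyloxybenzaldehyde with an ω,2-dihydroxyacetophenone. A chiral Brønsted acid ionises it and recloses it through carbon. This one operation contracts the ring, forms C2–C3, frees the 3-OH and funnels both acetal enantiomers into the (2R,3R)-ketol. Negishi coupling at C8 with a 3'-zincated apigenin tribenzyl ether and hydrogenolysis finish the synthesis.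

Key step: step 5

Assumption: the sense of induction of the chiral acid cannot be predicted for this substrate class, so the route is written for the enantiomer of the acid that leads to the (2R,3R) series; the C8–C3' biaryl axis (ortho groups O, O, O, H) is taken as freely rotating, in line with a target that carries no axial descriptor.

Step 1
Reactants: 1 2',4',6'-trihydroxyacetophenone
Product: 2 1-[2,4-bis(benzyloxy)-6-hydroxyphenyl]ethanone
Conditions: BnBr (2.05 equiv), K2CO3, DMF, 25 °C
Reagents that add atoms: benzyl bromide, BrCc1ccccc1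
Why: Williamson etherification, in which the hydroxyl left hydrogen-bonded to the acetyl carbonyl is the least nucleophilic, so that two equivalents of benzyl bromide should stop at the dibenzyl ether.

Step 2
Reactants: 2 1-[2,4-bis(benzyloxy)-6-hydroxyphenyl]ethanone
Product: 3 1-[4,6-bis(benzyloxy)-2-hydroxy-3-iodophenyl]ethanone
Conditions: N-iodosuccinimide (1.0 equiv), CF3CO2H (10 mol %), MeCN, 0 °C
Reagents that add atoms: N-iodosuccinimide, O=C1CCC(=O)N1I
Why: Electrophilic aromatic iodination, which in 2-hydroxy-4,6-dialkoxyacetophenones goes to C3, ortho to the free chelated phenol, the carbon that becomes C8 of ring A.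

Step 3
Reactants: 3 1-[4,6-bis(benzyloxy)-2-hydroxy-3-iodophenyl]ethanone
Product: 6 1-[4,6-bis(benzyloxy)-2-hydroxy-3-iodophenyl]-2-hydroxyethanone, via bis-silyl enol ether 4 (not isolated), via bis-silyl ketol 5 (not isolated)
Conditions: Me3SiOSO2CF3 (2.4 equiv), Et3N, CH2Cl2, 0 °C; then mCPBA, CH2Cl2, −20 °C; then citric acid (cat.), MeOH, 25 °C
Reagents that add atoms: mCPBA, OOC(=O)c1cccc(Cl)c1; trimethylsilyl triflate, C[Si](C)(C)OS(=O)(=O)C(F)(F)F (silyl groups stay only in 4 and 5)
Why: Rubottom oxidation: double silylation gives enol silane 4, the peracid epoxidises this most electron-rich alkene faster than it touches the arene or the aryl iodide, silyl migration gives 5, and methanolysis frees both hydroxyls.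

Step 4
Reactants: 6 1-[4,6-bis(benzyloxy)-2-hydroxy-3-iodophenyl]-2-hydroxyethanone; 7 4-(benzyloxy)benzaldehyde
Product: 9 (±)-6,8-bis(benzyloxy)-2-[4-(benzyloxy)phenyl]-9-iodo-4H-1,3-benzodioxepin-5-one, via dimethyl acetal 8 (not isolated)
Conditions: 7, HC(OMe)3, pyridinium p-toluenesulfonate (cat.), MeOH, 25 °C, evaporate; then 6, pyridinium p-toluenesulfonate (cat.), 5 Å molecular sieves, CH2Cl2, 25–40 °C
Reagents that add atoms: trimethyl orthoformate, COC(OC)OC (methoxy groups stay only in 8)
Why: Acid-catalysed transacetalisation driven by uptake of methanol in the sieves, in which the primary alcohol exchanges first and the phenol then closes the seven-membered ring, the weak acid being unable to enolise the ketone; the acetal carbon forms as a racemate, which step 5 makes irrelevant.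

Step 5
Reactants: 9 (±)-6,8-bis(benzyloxy)-2-[4-(benzyloxy)phenyl]-9-iodo-4H-1,3-benzodioxepin-5-one
Product: 11 (2R,3R)-5,7-bis(benzyloxy)-2-[4-(benzyloxy)phenyl]-3-hydroxy-8-iodochroman-4-one, via oxocarbenium enediol 10 (not isolated)
Conditions: 3,3'-bis(2,4,6-triisopropylphenyl)-1,1'-binaphthyl-2,2'-diyl N-(trifluoromethylsulfonyl)phosphoramide (10 mol %, the enantiomer that delivers (2R,3R)-11), dry toluene (0.02 M), N2, 30 °C
Reagents that add atoms: none
Why: Proposed new method: (benzodioxepine numbering) the chiral acid ionises the acetal bond C2–O3 of 9 fast and reversibly, which racemises C2, and its conjugate base then enolises the freed α-hydroxy ketone in the slow step to the oxocarbenium enediol 10, whose carbon C4 attacks C2, so that O3 leaves the ring and becomes the 3-OH (net [1,2] O-to-C shift, seven- to six-membered). The closest known reaction types are the Petasis–Ferrier-type O-to-C ring contraction of seven-membered cyclic vinyl acetals under chiral phosphoric acids, the Mukaiyama-type addition of enol derivatives to acetal-derived oxocarbenium ions, and Brønsted-acid enol catalysis. The new ring closes in the 6-(enolendo)-endo-trig mode. C2 is set by the chiral counteranion, which is hydrogen-bonded to the enediol and ion-paired with the planar oxocarbenium carbon and so chooses its face for both enantiomers of 9 (dynamic, enantioconvergent), while C3 is set by C2, because the diequatorial trans ketol is favoured in the half-chair closure and any cis isomer epimerises through the same enediol. The step needs attack through C4 and not C5, which is secured because attack by C4 places the charge on C5 next to OH and the trialkoxyaryl ring and builds no quaternary centre, and a five-membered hydroxy aldehyde from C5 attack would be corrected by acid-catalysed α-ketol ring expansion to the same conjugated ketone. Ionisation of C2–O1 is a reversible dead end, and in 11 the C2–O1 bond is an ether and no longer an acetal, so it should ionise far more slowly, which protects C2 once it is set.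

Step 6
Reactants: 12 4-hydroxy-3-iodobenzaldehyde
Product: 13 4-(benzyloxy)-3-iodobenzaldehyde
Conditions: BnBr (1.1 equiv), K2CO3, DMF, 25 °C
Reagents that add atoms: benzyl bromide, BrCc1ccccc1
Why: Williamson etherification of the only acidic hydroxyl.

Step 7
Reactants: 2 1-[2,4-bis(benzyloxy)-6-hydroxyphenyl]ethanone; 13 4-(benzyloxy)-3-iodobenzaldehyde
Product: 14 (E)-1-[2,4-bis(benzyloxy)-6-hydroxyphenyl]-3-[4-(benzyloxy)-3-iodophenyl]prop-2-en-1-one
Conditions: KOH (aq., 50 %), EtOH, 25 °C
Reagents that add atoms: none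
Why: Claisen–Schmidt condensation, whose E1cB dehydration gives the thermodynamically favoured E-enone.

Step 8
Reactants: 14 (E)-1-[2,4-bis(benzyloxy)-6-hydroxyphenyl]-3-[4-(benzyloxy)-3-iodophenyl]prop-2-en-1-one
Product: 15 5,7-bis(benzyloxy)-2-[4-(benzyloxy)-3-iodophenyl]-4H-chromen-4-one
Conditions: I2 (10 mol %), DMSO, 120 °C
Reagents that add atoms: none
Why: Iodine-catalysed oxidative cyclisation of a 2'-hydroxychalcone (oxa-Michael closure, α-iodination, loss of HI) with DMSO as terminal oxidant, conditions under which benzyl ethers and the aryl iodide should survive.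

Step 9
Reactants: 15 5,7-bis(benzyloxy)-2-[4-(benzyloxy)-3-iodophenyl]-4H-chromen-4-one; 11 (2R,3R)-5,7-bis(benzyloxy)-2-[4-(benzyloxy)phenyl]-3-hydroxy-8-iodochroman-4-one
Product: 17 (2R,3R)-5,7-bis(benzyloxy)-8-{2-(benzyloxy)-5-[5,7-bis(benzyloxy)-4-oxo-4H-chromen-2-yl]phenyl}-2-[4-(benzyloxy)phenyl]-3-hydroxychroman-4-one, via arylzinc iodide 16 (not isolated)
Conditions: 15, activated Zn dust, LiCl, THF, 50 °C; then slow addition to 11, Pd(OAc)2 (2 mol %), 2-dicyclohexylphosphino-2',6'-dimethoxybiphenyl (4 mol %), THF, 25 °C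
Reagents that add atoms: zinc, [Zn] (stays only in 16)
Why: Direct zinc insertion promoted by LiCl followed by Negishi coupling, chosen because it needs no base, so that neither C2 (retro-oxa-Michael) nor C3 (enolisation) of 11 is put at risk, and because coupling with the dialkylbiarylphosphine catalyst outruns protonation of the arylzinc by the free secondary alcohol when the zinc reagent is added slowly.

Step 10
Reactants: 17 (2R,3R)-5,7-bis(benzyloxy)-8-{2-(benzyloxy)-5-[5,7-bis(benzyloxy)-4-oxo-4H-chromen-2-yl]phenyl}-2-[4-(benzyloxy)phenyl]-3-hydroxychroman-4-one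
Product: 18 (2R,3R)-8-[5-(5,7-dihydroxy-4-oxo-4H-chromen-2-yl)-2-hydroxyphenyl]-3,5,7-trihydroxy-2-(4-hydroxyphenyl)chroman-4-one (CNP0374521.1)
Conditions: H2 (1 atm), 10 % Pd/C, THF–MeOH, 25 °C
Reagents that add atoms: none
Why: Catalytic hydrogenolysis of the six aryl benzyl ethers under neutral conditions, the standard way to unmask dihydroflavonols, which should leave the flavone double bond, the ketol and the C2–O1 bond untouched.

Compound list
1 | 2',4',6'-trihydroxyacetophenone | CC(=O)c1c(O)cc(O)cc1O | starting material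
2 | 1-[2,4-bis(benzyloxy)-6-hydroxyphenyl]ethanone | CC(=O)c1c(O)cc(OCc2ccccc2)cc1OCc1ccccc1 | intermediate
3 | 1-[4,6-bis(benzyloxy)-2-hydroxy-3-iodophenyl]ethanone | CC(=O)c1c(O)c(I)c(OCc2ccccc2)cc1OCc1ccccc1 | intermediate
4 | 1-[4,6-bis(benzyloxy)-3-iodo-2-(trimethylsilyloxy)phenyl]ethenyl trimethylsilyl ether | C=C(O[Si](C)(C)C)c1c(O[Si](C)(C)C)c(I)c(OCc2ccccc2)cc1OCc1ccccc1 | intermediate (not isolated)
5 | 1-[4,6-bis(benzyloxy)-3-iodo-2-(trimethylsilyloxy)phenyl]-2-(trimethylsilyloxy)ethanone | C[Si](C)(C)OCC(=O)c1c(O[Si](C)(C)C)c(I)c(OCc2ccccc2)cc1OCc1ccccc1 | intermediate (not isolated)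
6 | 1-[4,6-bis(benzyloxy)-2-hydroxy-3-iodophenyl]-2-hydroxyethanone | OCC(=O)c1c(O)c(I)c(OCc2ccccc2)cc1OCc1ccccc1 | intermediate
7 | 4-(benzyloxy)benzaldehyde | O=Cc1ccc(OCc2ccccc2)cc1 | starting material
8 | 1-(benzyloxy)-4-(dimethoxymethyl)benzene | COC(OC)c1ccc(OCc2ccccc2)cc1 | intermediate (not isolated)
9 | (±)-6,8-bis(benzyloxy)-2-[4-(benzyloxy)phenyl]-9-iodo-4H-1,3-benzodioxepin-5-one (racemic at C2) | O=C1COC(c2ccc(OCc3ccccc3)cc2)Oc2c(I)c(OCc3ccccc3)cc(OCc3ccccc3)c21 | intermediate
10 | ring-opened aryloxy-oxocarbenium ion bearing the 1,2-enediol side chain (cation, paired with the catalyst anion) | OC=C(O)c1c(OCc2ccccc2)cc(OCc2ccccc2)c(I)c1[O+]=Cc1ccc(OCc2ccccc2)cc1 | intermediate (not isolated)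
11 | (2R,3R)-5,7-bis(benzyloxy)-2-[4-(benzyloxy)phenyl]-3-hydroxy-8-iodochroman-4-one | O=C1c2c(OCc3ccccc3)cc(OCc3ccccc3)c(I)c2O[C@H](c2ccc(OCc3ccccc3)cc2)[C@H]1O | intermediate
12 | 4-hydroxy-3-iodobenzaldehyde | O=Cc1ccc(O)c(I)c1 | starting material
13 | 4-(benzyloxy)-3-iodobenzaldehyde | O=Cc1ccc(OCc2ccccc2)c(I)c1 | intermediate
14 | (E)-1-[2,4-bis(benzyloxy)-6-hydroxyphenyl]-3-[4-(benzyloxy)-3-iodophenyl]prop-2-en-1-one | O=C(/C=C/c1ccc(OCc2ccccc2)c(I)c1)c1c(O)cc(OCc2ccccc2)cc1OCc1ccccc1 | intermediate
15 | 5,7-bis(benzyloxy)-2-[4-(benzyloxy)-3-iodophenyl]-4H-chromen-4-one | O=c1cc(-c2ccc(OCc3ccccc3)c(I)c2)oc2cc(OCc3ccccc3)cc(OCc3ccccc3)c12 | intermediate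
16 | {2-(benzyloxy)-5-[5,7-bis(benzyloxy)-4-oxo-4H-chromen-2-yl]phenyl}zinc iodide | O=c1cc(-c2ccc(OCc3ccccc3)c([Zn]I)c2)oc2cc(OCc3ccccc3)cc(OCc3ccccc3)c12 | intermediate (not isolated)
17 | (2R,3R)-5,7-bis(benzyloxy)-8-{2-(benzyloxy)-5-[5,7-bis(benzyloxy)-4-oxo-4H-chromen-2-yl]phenyl}-2-[4-(benzyloxy)phenyl]-3-hydroxychroman-4-one | O=C1c2c(OCc3ccccc3)cc(OCc3ccccc3)c(-c3cc(-c4cc(=O)c5c(OCc6ccccc6)cc(OCc6ccccc6)cc5o4)ccc3OCc3ccccc3)c2O[C@H](c2ccc(OCc3ccccc3)cc2)[C@H]1O | intermediate
18 | (2R,3R)-8-[5-(5,7-dihydroxy-4-oxo-4H-chromen-2-yl)-2-hydroxyphenyl]-3,5,7-trihydroxy-2-(4-hydroxyphenyl)chroman-4-one | O=C1c2c(O)cc(O)c(-c3cc(-c4cc(=O)c5c(O)cc(O)cc5o4)ccc3O)c2O[C@H](c2ccc(O)cc2)[C@H]1O | target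

Total step count: 10. Longest linear sequence: 7 (steps 1, 2, 3, 4, 5, 9, 10).

Steps most likely to fail

Step 5. Enolisation may be too slow, so that the oxocarbenium ion is lost to hydrolysis or oligomerisation, or the counteranion may discriminate the two faces only weakly. The fallback uses known reaction types, sets out from 9 and comes back at 11, and still builds ring C by a change of ring size.
- KN(SiMe3)2 and Et3SiCl in THF at −78 °C turn 9 into the seven-membered cyclic vinyl acetal (±)-6,8-bis(benzyloxy)-2-[4-(benzyloxy)phenyl]-9-iodo-5-(triethylsilyloxy)-2H-1,3-benzodioxepine F1.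
- The chiral phosphoric acid 3,3'-bis(2,4,6-triisopropylphenyl)-1,1'-binaphthyl-2,2'-diyl hydrogen phosphate, of the handedness required for (2R)-F2, then brings about the known Petasis–Ferrier-type [1,3] O-to-C contraction of such vinyl acetals. This gives the five-membered (2R)-4,6-bis(benzyloxy)-2-[4-(benzyloxy)phenyl]-7-iodo-3-(triethylsilyloxy)-2,3-dihydro-1-benzofuran-3-carbaldehyde F2. Both C3 epimers serve, because C3 ends as the ketone carbon.
- HF·pyridine frees (2R)-4,6-bis(benzyloxy)-2-[4-(benzyloxy)phenyl]-3-hydroxy-7-iodo-2,3-dihydro-1-benzofuran-3-carbaldehyde F3.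
- The classical α-ketol rearrangement (Al(OtBu)3, toluene) expands the five-membered ring by one carbon. C2 migrates with retention to the formyl carbon and the thermodynamically favoured trans ketol 11 results.
- Should F1 close through C4 instead, simple desilylation of the product also ends in 11.

Step 4. The ring-closure equilibrium of the hindered, chelated phenol may be unfavourable, or the acetal may collapse early in an aldol-type reaction under prolonged acid. The fallback sets out from 5, taken on crude without methanolysis, and comes back at 9. Compounds 5 and 7 are combined with catalytic Me3SiOSO2CF3 in CH2Cl2 at −78 °C. This silyl-transfer acetalisation is kinetic and irreversible, driven by formation of a Si–O–Si bond rather than by an equilibrium, and it runs at a temperature where the ketone cannot enolise.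

Step 9. Zinc insertion into the electron-rich iodide may be sluggish, the free 3-OH may protonate the arylzinc, or oxidative addition at the hindered C8–I bond may be slow. The fallback sets out from 15 and 9 and comes back at 17. It forms the biaryl bond before any stereocentre that matters exists.
- Miyaura borylation of 15 (B2pin2, KOAc, PdCl2(dppf), dioxane) gives 5,7-bis(benzyloxy)-2-[4-(benzyloxy)-3-(4,4,5,5-tetramethyl-1,3,2-dioxaborolan-2-yl)phenyl]-4H-chromen-4-one F4.
- Suzuki–Miyaura coupling of F4 with the base-stable racemic acetal 9 uses Pd(OAc)2, 2-dicyclohexylphosphino-2',6'-dimethoxybiphenyl and K3PO4 in toluene–water. It gives (±)-6,8-bis(benzyloxy)-9-{2-(benzyloxy)-5-[5,7-bis(benzyloxy)-4-oxo-4H-chromen-2-yl]phenyl}-2-[4-(benzyloxy)phenyl]-4H-1,3-benzodioxepin-5-one F5.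
- The ring contraction of step 5 is then run on F5 and gives 17 directly. The acid loading is raised because the flavone carbonyl buffers the acid.

Further compounds
F1 | step 5 | (±)-6,8-bis(benzyloxy)-2-[4-(benzyloxy)phenyl]-9-iodo-5-(triethylsilyloxy)-2H-1,3-benzodioxepine | CC[Si](CC)(CC)OC1=COC(c2ccc(OCc3ccccc3)cc2)Oc2c(I)c(OCc3ccccc3)cc(OCc3ccccc3)c21
F2 | step 5 | (2R)-4,6-bis(benzyloxy)-2-[4-(benzyloxy)phenyl]-7-iodo-3-(triethylsilyloxy)-2,3-dihydro-1-benzofuran-3-carbaldehyde (C3 either way) | O=CC1(O[Si](CC)(CC)CC)c2c(OCc3ccccc3)cc(OCc3ccccc3)c(I)c2O[C@@H]1c1ccc(OCc2ccccc2)cc1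
F3 | step 5 | (2R)-4,6-bis(benzyloxy)-2-[4-(benzyloxy)phenyl]-3-hydroxy-7-iodo-2,3-dihydro-1-benzofuran-3-carbaldehyde (C3 either way) | O=CC1(O)c2c(OCc3ccccc3)cc(OCc3ccccc3)c(I)c2O[C@@H]1c1ccc(OCc2ccccc2)cc1
F0 | step 4 | none | none
F4 | step 9 | 5,7-bis(benzyloxy)-2-[4-(benzyloxy)-3-(4,4,5,5-tetramethyl-1,3,2-dioxaborolan-2-yl)phenyl]-4H-chromen-4-one | O=c1cc(-c2ccc(OCc3ccccc3)c(B3OC(C)(C)C(C)(C)O3)c2)oc2cc(OCc3ccccc3)cc(OCc3ccccc3)c12
F5 | step 9 | (±)-6,8-bis(benzyloxy)-9-{2-(benzyloxy)-5-[5,7-bis(benzyloxy)-4-oxo-4H-chromen-2-yl]phenyl}-2-[4-(benzyloxy)phenyl]-4H-1,3-benzodioxepin-5-one | O=C1COC(c2ccc(OCc3ccccc3)cc2)Oc2c(-c3cc(-c4cc(=O)c5c(OCc6ccccc6)cc(OCc6ccccc6)cc5o4)ccc3OCc3ccccc3)c(OCc3ccccc3)cc(OCc3ccccc3)c21
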